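(The runs were computed for substances that don't exist; noise was put on by code.)

Turning percentages into amounts per litre is an easy step that changes the look of the earlier runs. At 15 min the south-east run holds 2.00 mM of target and the west run 2.06 mM, a difference of 0.0600 mM, which is less than the 0.100 mM by which one south-east reading scatters. Two amounts therefore carry the argument: the charge of solid substrate, and the mean target per litre at that time, 2.03 mM, the yield per litre. Their ratio is the percentage, and within the scatter of these two runs the target at that time reads as zero order in the solid charge.

| flask | solid substrate | remark | time |
|---|---|---|---|
| south-east | 20 mM | run made earlier |  |
| west | 29 mM | run made earlier |  |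
| flask | 39 mM |  | 15 min |

- south-east (time / min: target / %, solid substrate / %): 2.00: 0, 93.3; 5.00: 2.9, 83.5; 10.0: 7.0, 71.9; 15.0: 10.0, 60.3
- west (time / min: target / %, solid substrate / %): 2.00: 0.4, 95.2; 5.00: 1.8, 88.3; 10.0: 5.2, 80.7; 15.0: 7.1, 74.1

(readings scatter by 0.5 percentage points)

- in percentages every species weighs as the solid substrate in it: one homo dimer counts as two
- as a solid, counted per litre of solution: solid substrate
- the analysis behind the earlier runs scatters by 0.5 percentage points, standard deviation
- what may be going on: other conformer -> isomer of the product; starting material <-> other conformer; solid substrate <-> starting material; starting material -> target; 2 starting material -> homo dimer; target <-> isomer of the product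
- at the start none of the solid substrate is in solution

- maple: doubling the solubility of the solid substrate, all else as stated
- ash: doubling the dissolution coefficient of the solid substrate, all else as stated

- amount of target at 15 min, in percent of the solid substrate charged
- the change that raises the amount of target at 15 min, in percent of the solid substrate charged most ("none" if none brings more than 2 percentage points) (maple / ash / none)
- amount of target at 15 min, in percent of the solid substrate charged, after maple

Reckoned here, the flask with 39 mM of solid substrate gives 5.21% of target, and if maple doubles the yield per litre, 10.4%. The reading to watch is therefore the target in mM rather than in percent. The forecast, for which “dissolution doesn't depend on the solid load”, says 5.2%, names maple as best and gives 9.8% after it, somewhat below the doubled figure here.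

The flask gives 5.51%, which is 2.15 mM of target. The best change is maple, which gains 4.2 percentage points against 1.7 points for ash and reaches 9.72%.

    other conformer → isomer of the product (k = 0.00320 /s)
    starting material ⇌ other conformer (K = 2.50, k = 3.00 × 10⁻⁴ /s)
    solid substrate ⇌ starting material, rate k3*(cs3 - [starting material]) while solid is left; crystals form when [starting material] > cs3 (solubility = 4.20 mM, k = 0.00400 /s)
    starting material → target (k = 0.00120 /s)
    2 starting material → homo dimer (k = 0.350 /M/s)
    target ⇌ isomer of the product (K = 1.10, k = 5.10 × 10⁻⁵ /s)

A neighbouring flask with 160 mM of solid substrate, the time held, is reckoned from the same 2.03 mM at 1.27%, and it gives 1.34%. At 15.0 min that neighbour still holds 95.1% of its charge as solid substrate, and its target stands at 2.14 mM.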